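**Strategy.** Ring B of the aryltetralin is closed last, by making the C1–C2 bond. The 4-hydroxy-3,5-dimethoxyphenyl ring on C1 carries a free para-hydroxyl, so loss of water from a diaryl carbinol turns C1 into the exocyclic carbon of a para-quinone methide; C2, alpha to the C2a aldehyde, attacks it as an enamine. One operation forms C1–C2, closes ring B and sets C1 and C2 against the preset C3. The precursor is an open-chain (3R)-butanal carrying the ring A aryl (carbinol ortho) on C4 and a benzyloxymethyl arm on C3; C3 comes from an Evans allylation, the carbinol from an aryllithium addition to silylated syringaldehyde.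

Key step: step 11

Remark: tetralin numbering is used throughout (C1 aryl-bearing, C2/C2a, C3/C3a, C4, ring A = C4a to C8a); the C3a oxygen is carried as a benzyl ether, which tolerates the aryllithium, cannot trap the quinone methide or form a lactol, and leaves together with the ring A benzyl ether; 4-benzyloxy-3-methoxybenzaldehyde is taken as commercial.

**Route**

Step 1
Reactants: 1 4-benzyloxy-3-methoxybenzaldehyde
Product: 2 4-benzyloxy-2-bromo-5-methoxybenzaldehyde
Conditions: Br2, NaOAc, AcOH, rt
Reagents that add atoms: bromine, BrBr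
Why: Electrophilic aromatic bromination should go para to the methoxy group (ortho to the formyl group), the most activated free position, as in the 6-bromination of veratraldehyde; the acetate buffer protects the benzyl ether from HBr.

Step 2
Reactants: 2 4-benzyloxy-2-bromo-5-methoxybenzaldehyde; 3 Meldrum's acid
Product: 6 3-(4-benzyloxy-2-bromo-5-methoxyphenyl)propanoic acid, via arylidene Meldrum's acid 4 (not isolated), via benzyl Meldrum's acid 5 (not isolated)
Conditions: HCO2H/Et3N (5:2), DMF, 100 °C
Reagents that add atoms: none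
Why: Reductive alkylation of Meldrum's acid (Knoevenagel condensation, conjugate hydride transfer from formate, then ring opening and decarboxylation) should give the saturated acid without touching the aryl bromide or the benzyl ether.

Step 3
Reactants: 6 3-(4-benzyloxy-2-bromo-5-methoxyphenyl)propanoic acid; 7 (S)-4-benzyl-2-oxazolidinone
Product: 9 (4S)-4-benzyl-3-[3-(4-benzyloxy-2-bromo-5-methoxyphenyl)propanoyl]oxazolidin-2-one, via mixed pivalic anhydride 8 (not isolated)
Conditions: t-BuCOCl, Et3N, THF, −20 °C; then 7, LiCl, −20 °C to rt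
Reagents that add atoms: none
Why: N-acylation of the oxazolidinone through the mixed pivalic anhydride under LiCl/Et3N activation is the standard way to attach the auxiliary.

Step 4
Reactants: 9 (4S)-4-benzyl-3-[3-(4-benzyloxy-2-bromo-5-methoxyphenyl)propanoyl]oxazolidin-2-one; 10 allyl bromide
Product: 12 (4S)-4-benzyl-3-[(2S)-2-(4-benzyloxy-2-bromo-5-methoxybenzyl)pent-4-enoyl]oxazolidin-2-one, via sodium Z-enolate 11 (not isolated)
Conditions: NaN(SiMe3)2, THF, −78 °C; then 10, −78 to −40 °C
Reagents that add atoms: none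
Why: Evans alkylation: the chelated Z-enolate should be allylated on the face away from the 4-benzyl group of the (S)-auxiliary, which sets C3 in the sense that becomes (3R) in aldehyde 20 and in the target.

Step 5
Reactants: 12 (4S)-4-benzyl-3-[(2S)-2-(4-benzyloxy-2-bromo-5-methoxybenzyl)pent-4-enoyl]oxazolidin-2-one
Product: 13 (2S)-2-(4-benzyloxy-2-bromo-5-methoxybenzyl)pent-4-en-1-ol
Conditions: LiBH4, MeOH (1.1 equiv), THF, 0 °C
Reagents that add atoms: none
Why: Reductive cleavage of the N-acyl oxazolidinone by LiBH4 should give the primary alcohol without epimerisation and return the auxiliary; the aryl bromide and the alkene are inert.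

Step 6
Reactants: 13 (2S)-2-(4-benzyloxy-2-bromo-5-methoxybenzyl)pent-4-en-1-ol
Product: 14 1-benzyloxy-4-[(2S)-2-(benzyloxymethyl)pent-4-en-1-yl]-5-bromo-2-methoxybenzene
Conditions: NaH, BnBr, Bu4NI (cat.), THF/DMF, 0 °C to rt
Reagents that add atoms: benzyl bromide, BrCc1ccccc1
Why: Williamson etherification of the primary alkoxide; it removes the only acidic proton before the halogen–lithium exchange.

Step 7
Reactants: 15 syringaldehyde
Product: 16 4-(tert-butyldimethylsilyloxy)-3,5-dimethoxybenzaldehyde
Conditions: TBSCl, imidazole, DMF, rt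
Reagents that add atoms: tert-butyldimethylsilyl chloride, CC(C)(C)[Si](C)(C)Cl
Why: Silylation of the phenol makes the aldehyde a clean electrophile for the aryllithium and shields the phenol from periodate in step 9.

Step 8
Reactants: 14 1-benzyloxy-4-[(2S)-2-(benzyloxymethyl)pent-4-en-1-yl]-5-bromo-2-methoxybenzene; 16 4-(tert-butyldimethylsilyloxy)-3,5-dimethoxybenzaldehyde
Product: 18 {5-benzyloxy-2-[(2S)-2-(benzyloxymethyl)pent-4-en-1-yl]-4-methoxyphenyl}[4-(tert-butyldimethylsilyloxy)-3,5-dimethoxyphenyl]methanol (both carbinol epimers), via aryllithium 17 (not isolated)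
Conditions: n-BuLi, THF, −78 °C; then 16, −78 to −30 °C; H2O
Reagents that add atoms: none
Why: Bromine–lithium exchange followed by 1,2-addition to the non-enolisable aldehyde should give the diaryl carbinol; its configuration is irrelevant because this carbon is planarised in step 11.

Step 9
Reactants: 18 the diaryl carbinol of step 8
Product: 19 (3R)-3-(benzyloxymethyl)-4-{4-benzyloxy-2-[hydroxy(4-(tert-butyldimethylsilyloxy)-3,5-dimethoxyphenyl)methyl]-5-methoxyphenyl}butanal
Conditions: OsO4 (2 mol %), NaIO4, 2,6-lutidine, dioxane/H2O 3:1, rt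
Reagents that add atoms: osmium tetroxide, O=[Os](=O)(=O)=O; sodium periodate, [Na+].[O-]I(=O)(=O)=O
Why: Lemieux–Johnson cleavage (catalytic dihydroxylation, then periodate glycol cleavage) should turn the terminal alkene into the C2a aldehyde; the lutidine buffer protects the acid-labile carbinol.

Step 10
Reactants: 19 the silyl-protected carbinol aldehyde of step 9
Product: 20 (3R)-3-(benzyloxymethyl)-4-{4-benzyloxy-2-[hydroxy(4-hydroxy-3,5-dimethoxyphenyl)methyl]-5-methoxyphenyl}butanal
Conditions: Bu4NF, AcOH (1:1), THF, 0 °C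
Reagents that add atoms: none
Why: Fluoride cleaves the aryl silyl ether rapidly, and the acetic acid buffer keeps the enolisable aldehyde and the carbinol away from basic fluoride.

Step 11
Reactants: 20 (3R)-3-(benzyloxymethyl)-4-{4-benzyloxy-2-[hydroxy(4-hydroxy-3,5-dimethoxyphenyl)methyl]-5-methoxyphenyl}butanal
Product: 23 (1S,2R,3R)-7-benzyloxy-3-(benzyloxymethyl)-1-(4-hydroxy-3,5-dimethoxyphenyl)-6-methoxy-1,2,3,4-tetrahydronaphthalene-2-carbaldehyde, via quinone methide aldehyde 21 (not isolated), via quinone methide enamine 22 (not isolated)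
Conditions: (R)-2-[diphenyl(trimethylsilyloxy)methyl]pyrrolidine (20 mol %), 4-nitrobenzoic acid (40 mol %), CHCl3 (0.02 M), 40 °C
Reagents that add atoms: none
Why: The acid dehydrates the para-hydroxybenzhydrol to the syringyl para-quinone methide 21 and the amine condenses with the C2a aldehyde to the E-enamine 22, whose C2 adds to the exocyclic C1 in a 1,6-conjugate addition that re-aromatises the syringyl ring; the water lost in the dehydration hydrolyses the iminium ion and releases 23 and the catalyst. The closest known reaction type is the aminocatalytic 1,6-addition (alpha-alkylation) of aldehydes to para-quinone methides formed in situ from para-hydroxybenzyl alcohols, run here intramolecularly as in enamine-terminated domino additions to quinone methides. Ring B closes in a 6-exo-trig mode with respect to the C1=C(quinoid) bond (enol-exo with respect to the enamine). C1 is controlled by the preset C3 centre through a chair-like transition state in which the benzyloxymethyl arm on C3 and the quinoid ring on C1 are both pseudo-equatorial (1,3-cis), and the (R)-catalyst should reinforce this because its shielding group leaves open the enamine face that gives the (2R) centre (matched pair). C2 is formed on that face with the enamine carbon C2a equatorial and, being enolisable, equilibrates through the enamine to the isomer trans to both C1 and C3. The step needs intramolecular C-alkylation to outrun intermolecular capture of the quinone methide; the six-membered tether, high dilution and the absence of any free hydroxyl or second activated arene within reach (C3a and the ring A phenol are benzyl ethers) secure this.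

Step 12
Reactants: 23 the tetralin aldehyde of step 11
Product: 24 [(1S,2R,3R)-7-benzyloxy-3-(benzyloxymethyl)-1-(4-hydroxy-3,5-dimethoxyphenyl)-6-methoxy-1,2,3,4-tetrahydronaphthalen-2-yl]methanol
Conditions: NaBH4, MeOH/THF, 0 °C
Reagents that add atoms: none
Why: Borohydride reduction of the aldehyde gives the C2a primary alcohol and ends the epimerisability of C2.

Step 13
Reactants: 24 the mono-alcohol of step 12
Product: 25 (1S,2R,3R)-7-hydroxy-1-(4-hydroxy-3,5-dimethoxyphenyl)-6-methoxy-1,2,3,4-tetrahydronaphthalene-2,3-dimethanol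
Conditions: H2 (1 atm), Pd(OH)2/C, EtOAc/MeOH, rt
Reagents that add atoms: none
Why: Hydrogenolysis should remove the aryl and the alkyl benzyl ether together; the C1–H diarylmethine has no heteroatom leaving group and is not cleaved.

Step 14
Reactants: 25 the tetraol of step 13
Product: 26 the tetraacetate of 25 (two primary and two aryl acetates)
Conditions: Ac2O, pyridine, DMAP (cat.), rt
Reagents that add atoms: acetic anhydride, CC(=O)OC(C)=O
Why: Exhaustive DMAP-catalysed acylation acetylates all four hydroxyls, so no selectivity is asked of this step.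

Step 15
Reactants: 26 the tetraacetate of step 14
Product: 27 [(1S,2R,3R)-7-hydroxy-1-(4-hydroxy-3,5-dimethoxyphenyl)-6-methoxy-1,2,3,4-tetrahydronaphthalene-2,3-diyl]dimethyl diacetate (target)
Conditions: pyrrolidine (6 equiv), CH2Cl2, 0 °C to rt
Reagents that add atoms: none
Why: Chemoselective aminolysis: aryl acetates (phenoxide leaving group) react with a secondary amine far faster than primary alkyl acetates, so only the two phenols should be freed.

**Compound list**

1 | 4-benzyloxy-3-methoxybenzaldehyde | COc1cc(C=O)ccc1OCc1ccccc1 | starting material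
2 | 4-benzyloxy-2-bromo-5-methoxybenzaldehyde | COc1cc(C=O)c(Br)cc1OCc1ccccc1 | intermediate
3 | Meldrum's acid (2,2-dimethyl-1,3-dioxane-4,6-dione) | CC1(C)OC(=O)CC(=O)O1 | starting material
4 | 5-(4-benzyloxy-2-bromo-5-methoxybenzylidene)-2,2-dimethyl-1,3-dioxane-4,6-dione | COc1cc(C=C2C(=O)OC(C)(C)OC2=O)c(Br)cc1OCc1ccccc1 | intermediate (not isolated)
5 | 5-(4-benzyloxy-2-bromo-5-methoxybenzyl)-2,2-dimethyl-1,3-dioxane-4,6-dione | COc1cc(CC2C(=O)OC(C)(C)OC2=O)c(Br)cc1OCc1ccccc1 | intermediate (not isolated)
6 | 3-(4-benzyloxy-2-bromo-5-methoxyphenyl)propanoic acid | COc1cc(CCC(=O)O)c(Br)cc1OCc1ccccc1 | intermediate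
7 | (S)-4-benzyl-2-oxazolidinone | O=C1N[C@@H](Cc2ccccc2)CO1 | starting material
8 | 3-(4-benzyloxy-2-bromo-5-methoxyphenyl)propanoic pivalic anhydride | COc1cc(CCC(=O)OC(=O)C(C)(C)C)c(Br)cc1OCc1ccccc1 | intermediate (not isolated)
9 | (4S)-4-benzyl-3-[3-(4-benzyloxy-2-bromo-5-methoxyphenyl)propanoyl]oxazolidin-2-one | O=C1N(C(=O)CCc2cc(OC)c(OCc3ccccc3)cc2Br)[C@@H](Cc2ccccc2)CO1 | intermediate
10 | allyl bromide | C=CCBr | starting material
11 | sodium Z-enolate of 9 | O=C1N(/C([O-])=C/Cc2cc(OC)c(OCc3ccccc3)cc2Br)[C@@H](Cc2ccccc2)CO1.[Na+] | intermediate (not isolated)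
12 | (4S)-4-benzyl-3-[(2S)-2-(4-benzyloxy-2-bromo-5-methoxybenzyl)pent-4-enoyl]oxazolidin-2-one | O=C1N(C(=O)[C@@H](CC=C)Cc2cc(OC)c(OCc3ccccc3)cc2Br)[C@@H](Cc2ccccc2)CO1 | intermediate
13 | (2S)-2-(4-benzyloxy-2-bromo-5-methoxybenzyl)pent-4-en-1-ol | OC[C@@H](CC=C)Cc1cc(OC)c(OCc2ccccc2)cc1Br | intermediate
14 | 1-benzyloxy-4-[(2S)-2-(benzyloxymethyl)pent-4-en-1-yl]-5-bromo-2-methoxybenzene | C=CC[C@H](COCc1ccccc1)Cc1cc(OC)c(OCc2ccccc2)cc1Br | intermediate
15 | syringaldehyde | COc1cc(C=O)cc(OC)c1O | starting material
16 | 4-(tert-butyldimethylsilyloxy)-3,5-dimethoxybenzaldehyde | COc1cc(C=O)cc(OC)c1O[Si](C)(C)C(C)(C)C | intermediate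
17 | aryllithium from 14 (lithium in place of bromine) | C=CC[C@H](COCc1ccccc1)Cc1cc(OC)c(OCc2ccccc2)cc1[Li] | intermediate (not isolated)
18 | {5-benzyloxy-2-[(2S)-2-(benzyloxymethyl)pent-4-en-1-yl]-4-methoxyphenyl}[4-(tert-butyldimethylsilyloxy)-3,5-dimethoxyphenyl]methanol, carbinol epimers | C=CC[C@H](COCc1ccccc1)Cc1cc(OC)c(OCc2ccccc2)cc1C(O)c1cc(OC)c(O[Si](C)(C)C(C)(C)C)c(OC)c1 | intermediate
19 | (3R)-3-(benzyloxymethyl)-4-{4-benzyloxy-2-[hydroxy(4-(tert-butyldimethylsilyloxy)-3,5-dimethoxyphenyl)methyl]-5-methoxyphenyl}butanal | O=CC[C@H](COCc1ccccc1)Cc1cc(OC)c(OCc2ccccc2)cc1C(O)c1cc(OC)c(O[Si](C)(C)C(C)(C)C)c(OC)c1 | intermediate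
20 | (3R)-3-(benzyloxymethyl)-4-{4-benzyloxy-2-[hydroxy(4-hydroxy-3,5-dimethoxyphenyl)methyl]-5-methoxyphenyl}butanal (key-step precursor) | O=CC[C@H](COCc1ccccc1)Cc1cc(OC)c(OCc2ccccc2)cc1C(O)c1cc(OC)c(O)c(OC)c1 | intermediate
21 | (3R)-3-(benzyloxymethyl)-4-{4-benzyloxy-2-[(3,5-dimethoxy-4-oxocyclohexa-2,5-dien-1-ylidene)methyl]-5-methoxyphenyl}butanal (para-quinone methide) | O=CC[C@H](COCc1ccccc1)Cc1cc(OC)c(OCc2ccccc2)cc1C=C1C=C(OC)C(=O)C(OC)=C1 | intermediate (not isolated)
22 | E-enamine of 21 with (R)-2-[diphenyl(trimethylsilyloxy)methyl]pyrrolidine | C[Si](C)(C)OC(c1ccccc1)(c1ccccc1)[C@H]1CCCN1/C=C/[C@H](COCc1ccccc1)Cc1cc(OC)c(OCc2ccccc2)cc1C=C1C=C(OC)C(=O)C(OC)=C1 | intermediate (not isolated)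
23 | (1S,2R,3R)-7-benzyloxy-3-(benzyloxymethyl)-1-(4-hydroxy-3,5-dimethoxyphenyl)-6-methoxy-1,2,3,4-tetrahydronaphthalene-2-carbaldehyde (key-step product) | COc1cc2c(cc1OCc1ccccc1)[C@H](c1cc(OC)c(O)c(OC)c1)[C@@H](C=O)[C@H](COCc1ccccc1)C2 | intermediate
24 | [(1S,2R,3R)-7-benzyloxy-3-(benzyloxymethyl)-1-(4-hydroxy-3,5-dimethoxyphenyl)-6-methoxy-1,2,3,4-tetrahydronaphthalen-2-yl]methanol | COc1cc2c(cc1OCc1ccccc1)[C@H](c1cc(OC)c(O)c(OC)c1)[C@@H](CO)[C@H](COCc1ccccc1)C2 | intermediate
25 | (1S,2R,3R)-7-hydroxy-1-(4-hydroxy-3,5-dimethoxyphenyl)-6-methoxy-1,2,3,4-tetrahydronaphthalene-2,3-dimethanol | COc1cc2c(cc1O)[C@H](c1cc(OC)c(O)c(OC)c1)[C@@H](CO)[C@H](CO)C2 | intermediate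
26 | tetraacetate of 25 | COc1cc2c(cc1OC(C)=O)[C@H](c1cc(OC)c(OC(C)=O)c(OC)c1)[C@@H](COC(C)=O)[C@H](COC(C)=O)C2 | intermediate
27 | [(1S,2R,3R)-7-hydroxy-1-(4-hydroxy-3,5-dimethoxyphenyl)-6-methoxy-1,2,3,4-tetrahydronaphthalene-2,3-diyl]dimethyl diacetate | COc1cc2c(cc1O)[C@H](c1cc(OC)c(O)c(OC)c1)[C@@H](COC(C)=O)[C@H](COC(C)=O)C2 | target

**Step count**

Total: 15 steps. Longest linear sequence: 14 steps (steps 1–6 and 8–15, from 1); step 7 is a one-step branch.

**Steps most likely to fail**

1. Step 11. The quinone methide may be captured intermolecularly (oligomerisation, Friedel–Crafts attack by another ring A) faster than the enamine closes, or the facial selectivity at C1 may be poor. The fallback sets out from 19. TBSOTf/Et3N in CH2Cl2 at −78 °C should convert the aldehyde into its silyl enol ether and cap the carbinol, giving the bis-silylated enol ether F1. A catalytic amount of TMSOTf then ionises the doubly activated diarylmethyl silyl ether, and the enol ether closes onto the cation (intramolecular SN1-type Mukaiyama alkylation, same C1–C2 bond, same chair), giving the aryl-silylated tetralin aldehyde F2. Brief DBU treatment equilibrates C2 if needed, and Bu4NF/AcOH removes the aryl silyl group, which returns the route to 23.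

2. Step 10. Once the phenol is free, premature loss of water from the carbinol on work-up or on silica may start quinone methide formation and oligomerisation, and residual basic fluoride may trigger aldol self-condensation. The fallback sets out from 19. Acetylation of the carbinol (Ac2O, DMAP, Et3N, CH2Cl2) should give the diarylmethyl acetate F3. CsF in MeCN, in the presence of the amine catalyst of step 11, then removes the aryl silyl group; the phenoxide expels acetate, so 21 is generated without acid directly in the cyclisation flask. Compound 20 is bypassed and the route is rejoined at 23.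

3. Step 15. Aminolysis may stall at the hindered syringyl acetate, or on forcing begin to cleave the primary acetates. The fallback sets out from 25 and replaces selective deprotection by temporary protection. BnBr/K2CO3 in acetone alkylates only the two phenols, giving the bis(aryl benzyl ether) diol F4. Ac2O/pyridine then gives the diacetate F5, and hydrogenolysis (H2, Pd/C, EtOAc) frees both phenols and arrives at 27.

**Further compounds**

F1 | step 11 | tert-butyldimethylsilyl enol ether of 19 with the carbinol also O-silylated | CC(C)(C)[Si](C)(C)OC=C[C@H](COCc1ccccc1)Cc1cc(OC)c(OCc2ccccc2)cc1C(O[Si](C)(C)C(C)(C)C)c1cc(OC)c(O[Si](C)(C)C(C)(C)C)c(OC)c1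
F2 | step 11 | (1S,2R,3R)-7-benzyloxy-3-(benzyloxymethyl)-1-[4-(tert-butyldimethylsilyloxy)-3,5-dimethoxyphenyl]-6-methoxy-1,2,3,4-tetrahydronaphthalene-2-carbaldehyde | COc1cc2c(cc1OCc1ccccc1)[C@H](c1cc(OC)c(O[Si](C)(C)C(C)(C)C)c(OC)c1)[C@@H](C=O)[C@H](COCc1ccccc1)C2
F3 | step 10 | diarylmethyl acetate of 19 | O=CC[C@H](COCc1ccccc1)Cc1cc(OC)c(OCc2ccccc2)cc1C(OC(C)=O)c1cc(OC)c(O[Si](C)(C)C(C)(C)C)c(OC)c1
F4 | step 15 | (1S,2R,3R)-7-benzyloxy-1-(4-benzyloxy-3,5-dimethoxyphenyl)-6-methoxy-1,2,3,4-tetrahydronaphthalene-2,3-dimethanol | COc1cc2c(cc1OCc1ccccc1)[C@H](c1cc(OC)c(OCc3ccccc3)c(OC)c1)[C@@H](CO)[C@H](CO)C2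
F5 | step 15 | diacetate of F4 | COc1cc2c(cc1OCc1ccccc1)[C@H](c1cc(OC)c(OCc3ccccc3)c(OC)c1)[C@@H](COC(C)=O)[C@H](COC(C)=O)C2
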